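**Retrosynthetic overview**
1. Target ⇐ reagent-controlled 1,2-reduction of an α-methylene cycloheptanone ⇐ ring expansion (1,2-alkyl shift) of a 1-ethynylcyclohexanol in a trans-hydrindene; the six-membered ring becomes the seven-membered ring and the methylidene carbon is inserted next to the ring fusion.
2. Side chain: the bond between the acetoxy carbon and the homomethallyl unit is made by Felkin-controlled Grignard addition to a lactol. The lactol comes from a cis-fused α-methyl-γ-lactone that fixes the ring-carbinol/side-chain cis relationship and the CH–CH3 centre.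
3. Cyclopentene: ring-closing metathesis of a trans allyl/isopropenyl pair installed by conjugate addition–enolate allylation on an enone-lactone.
4. Enone-lactone ⇐ (S)-cyclohex-2-en-1-ol by Johnson–Claisen rearrangement, selenolactonization–elimination, lactone methylation and allylic oxidation.
5. Ring order: cyclohexene (bought) → γ-lactone → cyclopentene → cycloheptane (by expansion of the six-membered ring); the lactone is opened before the expansion.

Assumption: (S)-cyclohex-2-en-1-ol (1, ≥98% ee) and the Grignard solutions 13 and 18 are bought as such.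
Locants used below are those of the target skeleton: C1/C5 ring fusion, C2–C4 cyclopentene (C4 carries CH3), C6 and C9 ring carbinol carbons, C7 ring carbon carrying the side chain, C8 ring CH2, C10 methylidene-bearing carbon, C11 CH(CH3), C12 CH(OAc), C13–C15 chain.

**Step 1**
Reactants: 1 (S)-cyclohex-2-en-1-ol; 2 trimethyl orthoacetate
Product: 4 methyl 2-[(1S)-cyclohex-2-en-1-yl]acetate, via ketene acetal 3 (not isolated)
Conditions: 2 (6 equiv), EtCO2H (5 mol%), 140 °C, sealed tube, MeOH bled off
Reagents that add atoms: none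
Why: Johnson–Claisen rearrangement; ketene acetal 3 rearranges through a chair-like [3,3] transition state on the face that carried oxygen, so the carbinol stereocentre of 1 is transferred to C7.

**Step 2**
Reactants: 4 methyl 2-[(1S)-cyclohex-2-en-1-yl]acetate
Product: 5 2-[(1S)-cyclohex-2-en-1-yl]acetic acid
Conditions: LiOH·H2O, THF/H2O 3:1, rt; then 1 M HCl
Reagents that add atoms: lithium hydroxide, [Li+].[OH-]
Why: Ester saponification; the allylic stereocentre is not acidic and is untouched.

**Step 3**
Reactants: 5 2-[(1S)-cyclohex-2-en-1-yl]acetic acid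
Product: 8 (3aS,7aR)-3a,4,5,7a-tetrahydro-1-benzofuran-2(3H)-one, via selenolactone 6 (not isolated), via selenoxide 7 (not isolated)
Conditions: PhSeCl, CH2Cl2, −78 °C; then 30% H2O2, THF, 0 °C → rt
Reagents that add atoms: none
Why: Phenylselenolactonization then selenoxide syn-elimination; anti addition through the two-atom tether can only give the cis-fused γ-lactone (C6–O cis to C7–C11), and the selenoxide eliminates away from the oxygen-bearing carbon to leave the C5=C1 alkene.

**Step 4**
Reactants: 8 (3aS,7aR)-3a,4,5,7a-tetrahydro-1-benzofuran-2(3H)-one; 9 iodomethane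
Product: 11 (3S,3aS,7aS)-3-methyl-3a,4,5,7a-tetrahydro-1-benzofuran-2(3H)-one, via lithium enolate 10 (not isolated)
Conditions: LiN(i-Pr)2 (1.1 equiv), THF, −78 °C; then 9, −78 → −40 °C
Reagents that add atoms: none
Why: Lactone enolate alkylation; iodomethane attacks the convex face of the cis-fused bicyclic enolate 10, which sets C11 with the methyl anti to the carbocycle.

**Step 5**
Reactants: 11 (3S,3aS,7aS)-3-methyl-3a,4,5,7a-tetrahydro-1-benzofuran-2(3H)-one
Product: 12 (3S,3aS,7aS)-3-methyl-3a,4-dihydro-1-benzofuran-2,5(3H,7aH)-dione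
Conditions: Rh2(caprolactamate)4 (1 mol%), t-BuOOH (70% aq., 5 equiv), ClCH2CH2Cl, rt → 40 °C
Reagents that add atoms: tert-butyl hydroperoxide, CC(C)(C)OO
Why: Dirhodium-catalysed allylic C–H oxidation; C9 is the only allylic methylene (the other allylic carbon already bears the acyloxy group), so the C9 enone forms without touching a stereocentre.

**Step 6**
Reactants: 12 (3S,3aS,7aS)-3-methyl-3a,4-dihydro-1-benzofuran-2,5(3H,7aH)-dione; 13 isopropenylmagnesium bromide; 14 allyl bromide
Product: 16 (3S,3aS,6R,7S,7aR)-3-methyl-6-(prop-2-en-1-yl)-7-(prop-1-en-2-yl)hexahydro-1-benzofuran-2,5-dione, via magnesium enolate 15 (not isolated)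
Conditions: 13 (1.3 equiv), CuBr·SMe2 (10 mol%), THF, −78 °C; then 14 (3 equiv), DMPU, −78 → −20 °C
Reagents that add atoms: none
Why: Copper-catalysed conjugate addition with enolate allylation (three-component coupling); the isopropenyl group adds to C5 on the convex face anti to the C6–O bond and 14 alkylates enolate 15 at C1 trans to it, setting C5 and C1.

**Step 7**
Reactants: 16 (3S,3aS,6R,7S,7aR)-3-methyl-6-(prop-2-en-1-yl)-7-(prop-1-en-2-yl)hexahydro-1-benzofuran-2,5-dione
Product: 17 tricyclic keto-lactone (trans-fused 4-methylcyclopentene/cyclohexan-9-one carrying the cis-fused α-methyl-γ-lactone across C6–O and C7; 1R,5S,6R,7S,11S)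
Conditions: second-generation Grubbs catalyst (3 mol%), CH2Cl2, 40 °C
Reagents that add atoms: none
Why: Ring-closing metathesis of the allyl/isopropenyl pair; loss of ethylene closes the trisubstituted cyclopentene, and the trans-diequatorial arrangement gives the trans ring fusion without touching a stereocentre.

**Step 8**
Reactants: 17 tricyclic keto-lactone; 18 ethynylmagnesium bromide
Product: 19 (9S)-9-ethynyl-9-hydroxy lactone (tertiary propargylic alcohol of 17; OH α and axial, ethynyl β)
Conditions: 18 (1.5 equiv), LaCl3·2LiCl (0.3 equiv), THF, −78 °C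
Reagents that add atoms: none
Why: Lanthanum-promoted Grignard 1,2-addition; the ketone reacts far faster than the lactone at −78 °C with little enolisation, the acetylide enters from the β face away from the axial C7–C11 bond, and this C9 centre is erased again in step 11.

**Step 9**
Reactants: 19 (9S)-9-ethynyl-9-hydroxy lactone; 20 4-bromo-2-methylbut-1-ene (used as its Grignard reagent)
Product: 22 (3aS,4R,5S,7S,7aR)-7-ethynyl-5-[(2S,3S)-3-hydroxy-6-methylhept-6-en-2-yl]-3-methyl-3a,4,5,6,7,7a-hexahydro-1H-indene-4,7-diol, via lactol 21 (not isolated)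
Conditions: i-Bu2AlH (2.3 equiv), CH2Cl2, −78 °C; then CH2=C(CH3)CH2CH2MgBr (6 equiv; from 20, Mg, THF), −78 → 0 °C; aq. potassium sodium tartrate
Reagents that add atoms: none
Why: Lactone half-reduction then Grignard addition to the α-methyl aldehyde released from lactolate 21; Felkin–Anh attack anti to the ring carbon C7 gives the 11,12-syn (12S) alcohol, and the excess reagent covers the tertiary OH and alkyne protons.

**Step 10**
Reactants: 22 triol; 23 acetic anhydride
Product: 24 (2S,3S)-2-[(3aS,4R,5S,7S,7aR)-7-ethynyl-4,7-dihydroxy-3-methyl-3a,4,5,6,7,7a-hexahydro-1H-inden-5-yl]-6-methylhept-6-en-3-yl acetate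
Conditions: 23 (1.3 equiv), pyridine, CH2Cl2, −20 → 0 °C
Reagents that add atoms: none
Why: Chemoselective O-acylation; C12–OH is the only accessible hydroxyl, because C9–OH is tertiary and C6–OH is flanked by two ring methines and the C4 methyl.

**Step 11**
Reactants: 24 propargylic alcohol acetate
Product: 25 (2S,3S)-2-[(3aS,4R,5S,8aR)-4-hydroxy-3-methyl-8-methylidene-7-oxo-1,3a,4,5,6,7,8,8a-octahydroazulen-5-yl]-6-methylhept-6-en-3-yl acetate
Conditions: (L1)AuCl (5 mol%), AgNTf2 (5 mol%), 4 Å MS, PhCF3, 40 °C; L1 = 2-(di-1-adamantylphosphanyl)-3′-(pyrrolidin-1-ylcarbonyl)biphenyl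
Reagents that add atoms: none
Why: Proposed new method: gold-catalysed ring-expanding semipinacol shift of an unstrained 1-ethynylcyclohexanol to a 2-methylenecycloheptanone; monovalent gold activates the alkyne while the ligand's remote amide hydrogen-bonds the C9–OH anti to gold, so that O–H deprotonation is concerted with anti-periplanar 1,2-migration of the more substituted ring carbon C1 (with retention) onto C10, and the amide-held proton then cleaves the vinyl–gold bond to release the exo-methylene ketone; the alkyne-to-enone change is strongly exergonic even without ring strain, the C6–OH is trans to the ethynyl group and cannot reach it, and the closest known reaction is the strain-driven gold-catalysed ring expansion of 1-alkynylcyclobutanols and 1-alkynylcyclopropanols to alkylidene cycloalkanones, not shown for cyclohexanols.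

**Step 12**
Reactants: 25 α-methylene cycloheptanone
Product: 26 (2S,3S)-2-[(3aS,4R,5S,7R,8aR)-4,7-dihydroxy-3-methyl-8-methylidene-1,3a,4,5,6,7,8,8a-octahydroazulen-5-yl]-6-methylhept-6-en-3-yl acetate (target, CNP0327794.2)
Conditions: (S)-2-methyl-CBS-oxazaborolidine (20 mol%), catecholborane (3 equiv), toluene, −78 °C; then MeOH, aq. NaHCO3
Reagents that add atoms: none
Why: Corey–Bakshi–Shibata reduction; reagent-controlled 1,2-hydride delivery with the sp2 carbon C10 as the large group gives the 9R allylic alcohol, and catecholborane at −78 °C leaves the acetate and the alkenes alone.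

**Compound list**
1 | (S)-cyclohex-2-en-1-ol | O[C@@H]1C=CCCC1 | starting material
2 | trimethyl orthoacetate | COC(C)(OC)OC | starting material
3 | (S)-cyclohex-2-en-1-yl methyl ketene acetal | C=C(OC)O[C@@H]1C=CCCC1 | intermediate
4 | methyl 2-[(1S)-cyclohex-2-en-1-yl]acetate | COC(=O)C[C@@H]1CCCC=C1 | intermediate
5 | 2-[(1S)-cyclohex-2-en-1-yl]acetic acid | OC(=O)C[C@@H]1CCCC=C1 | intermediate
6 | (3aS,7R,7aR)-7-(phenylselanyl)hexahydro-1-benzofuran-2(3H)-one | O=C1C[C@@H]2CCC[C@@H]([Se]c3ccccc3)[C@@H]2O1 | intermediate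
7 | selenoxide of 6 | O=C1C[C@@H]2CCC[C@@H]([Se](=O)c3ccccc3)[C@@H]2O1 | intermediate
8 | (3aS,7aR)-3a,4,5,7a-tetrahydro-1-benzofuran-2(3H)-one | O=C1C[C@@H]2CCC=C[C@@H]2O1 | intermediate
9 | iodomethane | CI | starting material
10 | lithium enolate of 8 | [Li]OC1=C[C@@H]2CCC=C[C@@H]2O1 | intermediate
11 | (3S,3aS,7aS)-3-methyl-3a,4,5,7a-tetrahydro-1-benzofuran-2(3H)-one | O=C1[C@@H](C)[C@@H]2CCC=C[C@@H]2O1 | intermediate
12 | (3S,3aS,7aS)-3-methyl-3a,4-dihydro-1-benzofuran-2,5(3H,7aH)-dione | O=C1[C@@H](C)[C@@H]2CC(=O)C=C[C@@H]2O1 | intermediate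
13 | isopropenylmagnesium bromide | C=C(C)[Mg]Br | starting material
14 | allyl bromide | C=CCBr | starting material
15 | bromomagnesium enolate of the 7-isopropenyl ketone | O=C1[C@@H](C)[C@@H]2CC(O[Mg]Br)=C[C@@H](C(C)=C)[C@@H]2O1 | intermediate
16 | (3S,3aS,6R,7S,7aR)-3-methyl-6-(prop-2-en-1-yl)-7-(prop-1-en-2-yl)hexahydro-1-benzofuran-2,5-dione | O=C1[C@@H](C)[C@@H]2CC(=O)[C@H](CC=C)[C@@H](C(C)=C)[C@@H]2O1 | intermediate
17 | tricyclic keto-lactone (1R,5S,6R,7S,11S; trans-fused methylcyclopentene/cyclohexanone with cis-fused α-methyl-γ-lactone) | O=C1[C@@H](C)[C@@H]2CC(=O)[C@@H]3CC=C(C)[C@H]3[C@@H]2O1 | intermediate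
18 | ethynylmagnesium bromide | C#C[Mg]Br | starting material
19 | (9S)-9-ethynyl-9-hydroxy lactone (propargylic alcohol of 17) | O=C1[C@@H](C)[C@@H]2C[C@@](O)(C#C)[C@@H]3CC=C(C)[C@H]3[C@@H]2O1 | intermediate
20 | 4-bromo-2-methylbut-1-ene | C=C(C)CCBr | starting material
21 | lactol of 19 (formed as its aluminium alkoxide, C12 epimers) | OC1[C@@H](C)[C@@H]2C[C@@](O)(C#C)[C@@H]3CC=C(C)[C@H]3[C@@H]2O1 | intermediate
22 | (3aS,4R,5S,7S,7aR)-7-ethynyl-5-[(2S,3S)-3-hydroxy-6-methylhept-6-en-2-yl]-3-methyl-3a,4,5,6,7,7a-hexahydro-1H-indene-4,7-diol | C=C(C)CC[C@H](O)[C@@H](C)[C@@H]1C[C@@](O)(C#C)[C@@H]2CC=C(C)[C@H]2[C@@H]1O | intermediate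
23 | acetic anhydride | CC(=O)OC(C)=O | starting material
24 | (2S,3S)-2-[(3aS,4R,5S,7S,7aR)-7-ethynyl-4,7-dihydroxy-3-methyl-3a,4,5,6,7,7a-hexahydro-1H-inden-5-yl]-6-methylhept-6-en-3-yl acetate | C=C(C)CC[C@H](OC(C)=O)[C@@H](C)[C@@H]1C[C@@](O)(C#C)[C@@H]2CC=C(C)[C@H]2[C@@H]1O | intermediate
25 | (2S,3S)-2-[(3aS,4R,5S,8aR)-4-hydroxy-3-methyl-8-methylidene-7-oxo-1,3a,4,5,6,7,8,8a-octahydroazulen-5-yl]-6-methylhept-6-en-3-yl acetate | C=C(C)CC[C@H](OC(C)=O)[C@@H](C)[C@@H]1CC(=O)C(=C)[C@@H]2CC=C(C)[C@H]2[C@@H]1O | intermediate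
26 | (2S,3S)-2-[(3aS,4R,5S,7R,8aR)-4,7-dihydroxy-3-methyl-8-methylidene-1,3a,4,5,6,7,8,8a-octahydroazulen-5-yl]-6-methylhept-6-en-3-yl acetate | C=C(C)CC[C@H](OC(C)=O)[C@@H](C)[C@@H]1C[C@@H](O)C(=C)[C@@H]2CC=C(C)[C@H]2[C@@H]1O | target

**Step count and risk**
Total step count: 12. Longest linear sequence: 12 steps (1 → 26); all other inputs are bought reagents.

Three steps most likely to fail:

Step 11 (the new ring expansion). The unstrained ring may not shift, or Meyer–Schuster rearrangement or alkyne hydration may win. The fallback uses known semipinacol chemistry and sets out from 24. Semi-hydrogenation of the alkyne (H2, Pd/CaCO3–Pb(OAc)2, quinoline) gives the vinyl carbinol F1. Hydroxyl-directed epoxidation (VO(acac)2, t-BuOOH) gives the epoxy alcohol F2. BF3·OEt2 at −78 °C then triggers the 2,3-epoxy-alcohol semipinacol shift of C1 with ring enlargement to the β-hydroxy ketone F3. Mesylation of the primary alcohol gives the mesylate F4, and DBU elimination delivers 25, where the route is rejoined.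

Step 6 (conjugate addition to a γ-acyloxy enone). Copper reagents can cleave the γ-C–O bond reductively instead of adding; alkenyl copper species are poor electron donors and the β-carbon is unhindered, but the risk is real. The fallback avoids copper and sets out from 12. α-Iodination (I2, pyridine, CH2Cl2) gives the 2-iodoenone F5. Stille coupling (allylSnBu3, Pd2(dba)3, AsPh3, CuI, NMP) gives the 2-allylenone F6. Rhodium-catalysed 1,4-addition of potassium isopropenyltrifluoroborate ([Rh(OH)(cod)]2, dioxane/H2O, 60 °C) on the convex face, followed by DBU equilibration of C1 to the trans ketone, returns to 16.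

Step 9 (one-pot half-reduction/Grignard addition; C12 selectivity). The Felkin preference of a Grignard reagent for an α-methyl aldehyde is often only 3–5:1, and the lactolate may over-reduce. The fallback forms the C–C bond first and sets the centre by inversion; it sets out from 19. (3-Methylbut-3-en-1-yl)lithium (from 20 and t-BuLi, THF, −78 °C) adds once to the lactone to give the hydroxy ketone F7. Felkin-selective reduction with Li[HB(s-Bu)3] gives the (12R)-triol F8. Mitsunobu esterification with acetic acid (PPh3, DIAD) inverts C12 at the less hindered secondary alcohol and gives 24 directly, so step 10 is skipped.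

**Further compounds**
F1 | step 11 | 9-vinyl carbinol (alkyne of 24 reduced to alkene) | C=C(C)CC[C@H](OC(C)=O)[C@@H](C)[C@@H]1C[C@@](O)(C=C)[C@@H]2CC=C(C)[C@H]2[C@@H]1O
F2 | step 11 | 9-(oxiran-2-yl) carbinol (epoxy alcohol, epoxide epimers) | C=C(C)CC[C@H](OC(C)=O)[C@@H](C)[C@@H]1C[C@@](O)(C3CO3)[C@@H]2CC=C(C)[C@H]2[C@@H]1O
F3 | step 11 | 10-(hydroxymethyl)cycloheptan-9-one (β-hydroxy ketone) | C=C(C)CC[C@H](OC(C)=O)[C@@H](C)[C@@H]1CC(=O)C(CO)[C@@H]2CC=C(C)[C@H]2[C@@H]1O
F4 | step 11 | primary mesylate of F3 | C=C(C)CC[C@H](OC(C)=O)[C@@H](C)[C@@H]1CC(=O)C(COS(C)(=O)=O)[C@@H]2CC=C(C)[C@H]2[C@@H]1O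
F5 | step 6 | 2-iodoenone (iodine at C1 of 12) | O=C1[C@@H](C)[C@@H]2CC(=O)C(I)=C[C@@H]2O1
F6 | step 6 | 2-allylenone (allyl at C1 of 12) | O=C1[C@@H](C)[C@@H]2CC(=O)C(CC=C)=C[C@@H]2O1
F7 | step 9 | C12 ketone (γ-hydroxy ketone from lactone opening) | C=C(C)CCC(=O)[C@@H](C)[C@@H]1C[C@@](O)(C#C)[C@@H]2CC=C(C)[C@H]2[C@@H]1O
F8 | step 9 | (12R)-epimer of triol 22 | C=C(C)CC[C@@H](O)[C@@H](C)[C@@H]1C[C@@](O)(C#C)[C@@H]2CC=C(C)[C@H]2[C@@H]1O
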